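## Structural features

Renealtin A is a diarylheptanoid whose seven-carbon chain is folded into a single oxolane. O1 bridges C2 and C5; C2 carries a 4-hydroxy-3-methoxybenzyl group, C3 a free hydroxyl, C4 is a methylene, and C5 carries a CH2–C(=O)–aryl arm ending in the second guaiacyl ring. The three stereocentres are (2R,3R,5R), with all three substituents on one face of the ring. C2 and C3 are contiguous, whereas C5 is separated from them by C4 and relates to C2 only across the ring oxygen. The fragile element is the β-alkoxy aryl ketone: O1 is β to the carbonyl, so base or hot acid can open the ring by a retro-oxa-Michael reaction and scramble C5. The free phenols are oxidation-prone and have to be masked for most of the route. The real difficulty is the all-cis arrangement: cis- and trans-2,5-disubstituted oxolanes differ little in energy, and the C3 hydroxyl sits on the more hindered face. The key step exploits the array O1–C2–CH2Ar next to C3: with C3 as a ketone and C2 as a metal carbenoid carbon, the benzylic group can start on the oxygen that becomes O1 and be transferred to C2 while the O1–C2 bond closes the oxolane.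

## Logic of the disconnections

**18 from 17.** The two phenolic O–CH2Ph bonds are cut last. Benzyl ethers are chosen as phenol masks because they survive every acidic, basic and organometallic step. A 4-silyloxybenzyl ether on the migrating group, by contrast, would fragment through a quinone methide as soon as the silyl group was lost. The gain is a neutral final step that cannot trigger ring opening at C5. The demand is chemoselectivity: the aryl ketone must not be reduced.

**17 from 15 (through 16).** The C3–H bond is cut and the side-chain carbonyl is retraced to its dioxolane. This removes the most hindered stereocentre and leaves it to a bulky hydride. The hydride must attack anti to the two cis substituents, C2 and C5 must already be cis, and the aryl ketone must stay masked while hydride is present.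

**15 from 12 (through 13 and 14).** The O1–C2 and C2–CH2Ar bonds are cut together. Ring, benzylic C–C bond and the C2 stereocentre disappear, leaving an open chain with one stereocentre, one ether and a diazoketone. The forward step must channel the carbenoid to the ether oxygen rather than to C–H bonds, other oxygens or a second carbenoid. The benzylic group must go to carbon rather than to the enolate oxygen, and C2 must end up cis to C5, by equilibration if necessary.

**12 from 10 (through 11).** The C1–C2 bond of the diazoketone is cut, which leads back to a carboxylic acid. The activation has to be mild enough for the ketal and the electron-rich benzylic ether.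

**10 from 9, and 9 from 8.** The acid is retraced to its ethyl ester and the two ketal C–O bonds are cut to expose the aryl ketone. The ketal is needed so that only one ketone is present in the carbenoid and hydride steps. The demand is severe: a donor-deactivated aryl ketone with a β-alkoxy group must be ketalised without β-elimination and without loss of the acid-labile benzylic ether. This calls for aprotic conditions at low temperature.

**8 from 6 and 7.** The aryl–carbonyl bond is cut. This makes the route convergent and brings the second guaiacyl ring in as a catalogue boronic acid. The ketone synthesis must be neutral, because the acyl partner is a β-alkoxy carbonyl compound, and must leave the ethyl ester two carbons away untouched. A thiol ester–boronic acid coupling meets both conditions.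

**6 from 3 and 5 (5 from 4).** The secondary O–CH2Ar bond is cut. A β-hydroxy carbonyl compound cannot be alkylated under base (retro-aldol, elimination), so the benzylic group must be delivered as a cation equivalent under mild acid from an imidate made in one step from 4.

**3 from 2, and 2 from 1.** The acyl–S bond is cut, and the two differentiated arms are then recognised as the enantiotopic ester groups of a prochiral diester. One enzymatic hydrolysis supplies all the absolute stereochemistry (C5 of 18). The demand is high enantiotopic-group selectivity in the (S) sense, so that the acid arm becomes the aryl ketone arm and the ester arm the diazoketone arm.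

## Other disconnections considered

**Alternative 1:** The cut removes both exocyclic C–C bonds at C2 and C5 and traces the oxolane to furan A1. In the forward key step, Zn/Cu couple turns 1,1,3,3-tetrabromoacetone A2 into an oxyallyl cation that adds across the 2- and 5-positions of A1 in a [4+3] cycloaddition; the remaining bromines are reduced off in the same pot, giving the meso bicyclic ketone A3. The three-carbon ketone bridge would later be cleaved into the two side arms, for example by Baeyer–Villiger oxidation and lactone opening.

- In its favour: two bulk chemicals, one robust and scalable operation, and a cis relationship between the future C2 and C5 substituents that the bicycle enforces. On this point the alternative is better than the chosen plan, where the cis geometry rests on an equilibration at C2.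
- Against it here: A3 contains neither aryl group nor the C3 oxygen and is achiral. A desymmetrising step (asymmetric hydroboration) would have to decide which alkene carbon becomes C3. Exo-face addition would place that oxygen trans to both arms, so an inversion or an oxidation–reduction pair is needed. Both guaiacyl units would then have to be attached by two separate C–C bond formations, one of them an sp3–sp2 coupling at a carbon β to the ring oxygen.
- Comparison: mechanistically the cycloaddition is at least as dependable as carbenoid chemistry. Structurally it builds only the bare core, while the chosen key step closes the ring with both aryl-bearing arms in place. In step economy it is clearly inferior: desymmetrisation, inversion, ring cleavage and two arylations would put the count well above that of the chosen route.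

**Alternative 2:** The cut is the C4–C5 bond; O1–C5 is made beforehand by acetalisation. An (R)-3-aryllactic acid A4 (lactic acid itself would only deliver a methyl group at C2) and the dithiane-masked aldehyde A5 are condensed to a dioxolanone, which is methylenated to the enol acetal A6. In the forward key step, Al(i-Bu)3 ionises the acetal C–O bond of A6 to an aluminium enolate and an oxocarbenium ion, the enolate carbon closes onto it (Petasis–Ferrier rearrangement), and the same reagent reduces the C3 ketone by hydride transfer to give A7.

- In its favour: a convergent union of two fragments, no diazo chemistry, a C2 stereocentre taken intact from the hydroxy acid, and the C3 carbinol set in the same pot. On the security of C2 and on the saved reduction step the alternative is better than the chosen plan.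
- Against it here: the hydroxy acid needed belongs to the unnatural series and requires its own enantioselective preparation. A5 is a β-keto aldehyde equivalent that must itself be made and masked. The carbonyl methylenation with a titanium reagent (Cp2TiMe2) and the strongly Lewis-acidic aluminium reagent both have to tolerate sulfur and aryl silyl ethers. The five-membered version of the rearrangement closes in an endo mode that is less favourable than the six-membered case, so cis control at C5 depends on a single envelope transition state. Finally, the dithiane must be removed under oxidative or thiophilic conditions from an electron-rich, hydroxyl-bearing product.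
- Comparison: the key step makes one skeletal bond and two stereocentres, against two skeletal bonds and one stereocentre in the chosen step. Overall length should be about equal, with more of it spent on fragment synthesis.

**Alternative 3:** The cut is the O1–C2 bond alone. The substrate is the Z-configured homoallylic alcohol A8, already carrying both aryl groups and the ketone. In the forward key step, VO(Oi-Pr)3 with a chiral bishydroxamic acid ligand and tert-butyl hydroperoxide epoxidises the Z alkene under direction of the C5 hydroxyl to the cis-epoxide A9. The same hydroxyl then opens A9 at C2 in a 5-endo manner with inversion to give the bis-silyl ether A10.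

- In its favour: the C3 hydroxyl arrives free and necessarily cis to the C2 substituent, because a cis epoxide is opened anti. No C3 ketone, no reduction and no ketone protection are needed, and one desilylation finishes the synthesis. In endgame length and in the C2/C3 relationship this alternative is better than the chosen plan, and its total step count could be equal or lower.
- Against it here: A8 is a β-hydroxy aryl ketone with a skipped, benzylic Z alkene. It is prone to dehydration, retro-aldol cleavage and alkene migration into conjugation, and its enantioselective synthesis would need an aldol reaction of a β,γ-unsaturated aldehyde. Direction by a homoallylic hydroxyl is weaker than by an allylic one, so the face selectivity rests on the ligand, with a matched or mismatched pairing. The ring opening must prefer C2 over C3 although C2 carries no cation-stabilising group, and the electron-rich arene one carbon away can participate.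
- Comparison: the alternative concentrates three selectivity problems (face, regiochemistry of opening, chemoselectivity) in one step on a fragile substrate. The chosen plan spreads its risks over separately controllable steps on robust intermediates.

Key step: step 9

Assumption: 4 and 7 are treated as catalogue compounds in O-benzylated form, and the target is the all-cis (2R,3R,5R) isomer encoded by the SMILES.

## Route

Step 1
Reactants: 1 diethyl 3-hydroxyglutarate
Product: 2 (S)-5-ethoxy-3-hydroxy-5-oxopentanoic acid
Conditions: Novozym 435 (immobilised Candida antarctica lipase B), phosphate buffer pH 7, rt, pH-stat (1 M NaOH); then HCl to pH 2, EtOAc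
Reagents that add atoms: water, O
Why: Enzymatic desymmetrisation of a prochiral glutarate by enantiotopic-group-selective ester hydrolysis: the lipase is expected to cleave the pro-R ester arm, which fixes the carbinol centre that becomes C5 of the target. The carboxylate formed is a poor substrate, so hydrolysis should stop at the half-ester; the sense and level of induction are to be checked on 2 before going on.

Step 2
Reactants: 2 (S)-5-ethoxy-3-hydroxy-5-oxopentanoic acid
Product: 3 ethyl (R)-3-hydroxy-5-oxo-5-(phenylsulfanyl)pentanoate
Conditions: PhSH, DCC, DMAP (cat.), CH2Cl2, 0 °C → rt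
Reagents that add atoms: thiophenol, Sc1ccccc1
Why: Steglich-type carbodiimide thioesterification: the thiol is far more nucleophilic than the secondary hydroxyl towards the activated acyl species, so the hydroxyl can stay free, and the near-neutral conditions avoid dehydration. The stereocentre is untouched; the descriptor changes only through the priority rules.

Step 3
Reactants: 4 4-benzyloxy-3-methoxybenzyl alcohol
Product: 5 4-benzyloxy-3-methoxybenzyl 2,2,2-trichloroacetimidate
Conditions: Cl3CCN, DBU (cat.), CH2Cl2, 0 °C
Reagents that add atoms: trichloroacetonitrile, N#CC(Cl)(Cl)Cl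
Why: Base-catalysed addition of the benzylic alcohol to the nitrile (trichloroacetimidate formation). The electron-rich imidate ionises easily and is therefore used directly after filtration through base-washed silica.

Step 4
Reactants: 3 ethyl (R)-3-hydroxy-5-oxo-5-(phenylsulfanyl)pentanoate; 5 4-benzyloxy-3-methoxybenzyl 2,2,2-trichloroacetimidate
Product: 6 ethyl (R)-3-[(4-benzyloxy-3-methoxybenzyl)oxy]-5-oxo-5-(phenylsulfanyl)pentanoate
Conditions: PPTS (10 mol%), CH2Cl2, rt
Reagents that add atoms: none
Why: Acid-catalysed O-alkylation by a trichloroacetimidate: the donor-stabilised benzylic cation is transferred to the hydroxyl and neutral trichloroacetamide leaves. The β-hydroxy carbonyl compound never sees base, so retro-aldol cleavage and elimination are avoided, and the stereocentre is not involved.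

Step 5
Reactants: 6 ethyl (R)-3-[(4-benzyloxy-3-methoxybenzyl)oxy]-5-oxo-5-(phenylsulfanyl)pentanoate; 7 (4-benzyloxy-3-methoxyphenyl)boronic acid
Product: 8 ethyl (S)-3-[(4-benzyloxy-3-methoxybenzyl)oxy]-5-(4-benzyloxy-3-methoxyphenyl)-5-oxopentanoate
Conditions: Pd2(dba)3 (2.5 mol%), P(2-furyl)3 (10 mol%), Cu(O2C-2-thienyl) (1.5 equiv), THF, 50 °C
Reagents that add atoms: none
Why: Liebeskind–Srogl coupling: zerovalent palladium inserts into the acyl–S bond, the copper carboxylate binds sulfur and activates the boronic acid for base-free transmetalation, and reductive elimination gives the aryl ketone. The ethyl ester, the benzylic ether and the β-alkoxy carbonyl array are inert under these neutral conditions; the descriptor changes only through the priority rules.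

Step 6
Reactants: 8 ethyl (S)-3-[(4-benzyloxy-3-methoxybenzyl)oxy]-5-(4-benzyloxy-3-methoxyphenyl)-5-oxopentanoate
Product: 9 ethyl (S)-3-[(4-benzyloxy-3-methoxybenzyl)oxy]-4-[2-(4-benzyloxy-3-methoxyphenyl)-1,3-dioxolan-2-yl]butanoate
Conditions: (TMSOCH2)2, TMSOTf (10 mol%), CH2Cl2, –78 → –20 °C; pyridine quench
Reagents that add atoms: 1,2-bis(trimethylsilyloxy)ethane, C[Si](C)(C)OCCO[Si](C)(C)C
Why: Silyl triflate-catalysed ketalisation with the bis-silyl ether of the diol, run aprotic at low temperature and driven by formation of hexamethyldisiloxane. No water and no hot protic acid are involved, which should keep the acid-labile benzylic ether in place and avoid β-elimination. The ketal ensures that only one ketone is present in steps 9 and 10.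

Step 7
Reactants: 9 ethyl (S)-3-[(4-benzyloxy-3-methoxybenzyl)oxy]-4-[2-(4-benzyloxy-3-methoxyphenyl)-1,3-dioxolan-2-yl]butanoate
Product: 10 (S)-3-[(4-benzyloxy-3-methoxybenzyl)oxy]-4-[2-(4-benzyloxy-3-methoxyphenyl)-1,3-dioxolan-2-yl]butanoic acid
Conditions: LiOH·H2O, THF/H2O, 0 °C → rt; then cold 0.5 M HCl to pH 4
Reagents that add atoms: lithium hydroxide, [Li+].[OH-]
Why: Ester saponification: benzyl ethers and the dioxolane are stable to hydroxide, and careful cold acidification to pH 4 liberates the acid without hydrolysing the ketal.

Step 8
Reactants: 10 (S)-3-[(4-benzyloxy-3-methoxybenzyl)oxy]-4-[2-(4-benzyloxy-3-methoxyphenyl)-1,3-dioxolan-2-yl]butanoic acid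
Product: 12 (R)-1-diazo-4-[(4-benzyloxy-3-methoxybenzyl)oxy]-5-[2-(4-benzyloxy-3-methoxyphenyl)-1,3-dioxolan-2-yl]pentan-2-one, via mixed isobutyl carbonic anhydride 11 (not isolated)
Conditions: i-BuOCOCl, Et3N, THF, –20 °C; then CH2N2, Et2O, 0 °C → rt
Reagents that add atoms: diazomethane, C=[N+]=[N-]; isobutyl chloroformate, CC(C)COC(=O)Cl (its atoms remain only in 11)
Why: Acylation of diazomethane by a mixed carbonic anhydride (first stage of an Arndt–Eistert sequence). The activation is neutral to slightly basic, so the ketal and the benzylic ether survive, and the departing isobutyl carbonate takes up the proton of the acyldiazonium intermediate; the descriptor changes only through the priority rules.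

Step 9
Reactants: 12 (R)-1-diazo-4-[(4-benzyloxy-3-methoxybenzyl)oxy]-5-[2-(4-benzyloxy-3-methoxyphenyl)-1,3-dioxolan-2-yl]pentan-2-one
Product: 15 (2R,5R)-2-(4-benzyloxy-3-methoxybenzyl)-5-{[2-(4-benzyloxy-3-methoxyphenyl)-1,3-dioxolan-2-yl]methyl}oxolan-3-one, via cyclic oxonium ylide 13 (not isolated), via trans ketone epimer 14 (not isolated)
Conditions: Cu(hfacac)2 (5 mol%), CH2Cl2, reflux, slow addition of 12 at high dilution; then DBU (0.3 equiv), rt
Reagents that add atoms: none
Why: The divalent copper complex, in all likelihood reduced to the active lower-valent species by the diazo compound, releases N2 from 12 and gives an electrophilic copper carbenoid; a lone pair of the ether oxygen four atoms away traps it, closing the five-membered ring in exo fashion with respect to the C=Cu bond and giving the cyclic oxonium ylide 13. The O–CH2Ar bond of 13 then breaks homolytically and the caged pair of a donor-substituted benzyl radical and a captodative 3-oxooxolan-2-yl radical recombines at carbon, which is a [1,2]-Stevens rearrangement; the closest known reaction type is the copper- or rhodium-catalysed conversion of benzyl ethers of 4-hydroxy-1-diazobutan-2-ones into 2-benzyloxolan-3-ones. Chemoselectivity rests on ring size and catalyst: only the benzylic ether oxygen can reach the carbenoid through a five-membered transition state, whereas the dioxolane and aryl ether oxygens would need seven-membered or larger rings. The electron-poor hexafluoroacetylacetonate ligands favour ylide formation over C–H insertion, and slow addition at high dilution suppresses carbene dimers. The shift to carbon has to win over the [1,4]-shift to the enolate oxygen and over radical escape; the donor-substituted benzyl group migrates readily but can also show some [1,4]-migration, so this partition is the main uncertainty. C5 is not touched and keeps the configuration set in step 1. The new C2 centre is not expected to form selectively (recombination on the face the benzyl group left would favour the trans isomer 14), so control is thermodynamic: DBU added after nitrogen evolution has ceased epimerises C2 through the enolate, and the cis isomer 15, which can place both substituents pseudo-equatorially on the envelope, should predominate, probably by a modest margin. Residual 14 is separated and resubmitted to DBU.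

Step 10
Reactants: 15 (2R,5R)-2-(4-benzyloxy-3-methoxybenzyl)-5-{[2-(4-benzyloxy-3-methoxyphenyl)-1,3-dioxolan-2-yl]methyl}oxolan-3-one
Product: 17 (2R,3R,5R)-2-(4-benzyloxy-3-methoxybenzyl)-5-[2-(4-benzyloxy-3-methoxyphenyl)-2-oxoethyl]oxolan-3-ol, via dioxolane alcohol 16 (not isolated)
Conditions: LiBH(s-Bu)3, THF, –78 °C; then 2 M aq HCl, 0 °C → rt
Reagents that add atoms: water, O
Why: Diastereoselective ketone reduction with a bulky trialkylborohydride, followed by acid hydrolysis of the ketal in the same flask. Hydride is delivered to the C3 carbonyl from the face opposite the cis C2 and C5 substituents (the C2 benzylic group next to the carbonyl dominates), which places the hydroxyl cis to both. Aqueous acid then unmasks the aryl ketone; any bicyclic ketal formed transiently from the C3 hydroxyl should revert to the conjugated ketone.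

Step 11
Reactants: 17 (2R,3R,5R)-2-(4-benzyloxy-3-methoxybenzyl)-5-[2-(4-benzyloxy-3-methoxyphenyl)-2-oxoethyl]oxolan-3-ol
Product: 18 renealtin A, (2R,3R,5R)-2-(4-hydroxy-3-methoxybenzyl)-5-[2-(4-hydroxy-3-methoxyphenyl)-2-oxoethyl]oxolan-3-ol
Conditions: H2 (1 atm), Pd/C (10%), EtOAc, rt
Reagents that add atoms: none
Why: Catalytic hydrogenolysis of aryl benzyl ethers under neutral conditions: O-debenzylation is much faster than reduction of the donor-substituted aryl ketone, which becomes a vinylogous acid once its para-phenol is free. The absence of acid or base leaves the β-alkoxy ketone and C5 untouched.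

## Compound list

1 | diethyl 3-hydroxyglutarate | CCOC(=O)CC(O)CC(=O)OCC | starting material
2 | (S)-5-ethoxy-3-hydroxy-5-oxopentanoic acid | CCOC(=O)C[C@@H](O)CC(=O)O | intermediate
3 | ethyl (R)-3-hydroxy-5-oxo-5-(phenylsulfanyl)pentanoate | CCOC(=O)C[C@@H](O)CC(=O)Sc1ccccc1 | intermediate
4 | 4-benzyloxy-3-methoxybenzyl alcohol | COc1cc(CO)ccc1OCc1ccccc1 | starting material
5 | 4-benzyloxy-3-methoxybenzyl 2,2,2-trichloroacetimidate | COc1cc(COC(=N)C(Cl)(Cl)Cl)ccc1OCc1ccccc1 | intermediate
6 | ethyl (R)-3-[(4-benzyloxy-3-methoxybenzyl)oxy]-5-oxo-5-(phenylsulfanyl)pentanoate | CCOC(=O)C[C@@H](OCc1ccc(OCc2ccccc2)c(OC)c1)CC(=O)Sc1ccccc1 | intermediate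
7 | (4-benzyloxy-3-methoxyphenyl)boronic acid | COc1cc(B(O)O)ccc1OCc1ccccc1 | starting material
8 | ethyl (S)-3-[(4-benzyloxy-3-methoxybenzyl)oxy]-5-(4-benzyloxy-3-methoxyphenyl)-5-oxopentanoate | CCOC(=O)C[C@@H](OCc1ccc(OCc2ccccc2)c(OC)c1)CC(=O)c1ccc(OCc2ccccc2)c(OC)c1 | intermediate
9 | ethyl (S)-3-[(4-benzyloxy-3-methoxybenzyl)oxy]-4-[2-(4-benzyloxy-3-methoxyphenyl)-1,3-dioxolan-2-yl]butanoate | CCOC(=O)C[C@@H](OCc1ccc(OCc2ccccc2)c(OC)c1)CC1(c2ccc(OCc3ccccc3)c(OC)c2)OCCO1 | intermediate
10 | (S)-3-[(4-benzyloxy-3-methoxybenzyl)oxy]-4-[2-(4-benzyloxy-3-methoxyphenyl)-1,3-dioxolan-2-yl]butanoic acid | OC(=O)C[C@@H](OCc1ccc(OCc2ccccc2)c(OC)c1)CC1(c2ccc(OCc3ccccc3)c(OC)c2)OCCO1 | intermediate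
11 | mixed isobutyl carbonic anhydride of 10 | CC(C)COC(=O)OC(=O)C[C@@H](OCc1ccc(OCc2ccccc2)c(OC)c1)CC1(c2ccc(OCc3ccccc3)c(OC)c2)OCCO1 | intermediate (not isolated)
12 | (R)-1-diazo-4-[(4-benzyloxy-3-methoxybenzyl)oxy]-5-[2-(4-benzyloxy-3-methoxyphenyl)-1,3-dioxolan-2-yl]pentan-2-one | [N-]=[N+]=CC(=O)C[C@@H](OCc1ccc(OCc2ccccc2)c(OC)c1)CC1(c2ccc(OCc3ccccc3)c(OC)c2)OCCO1 | intermediate
13 | cyclic oxonium ylide, 1-(4-benzyloxy-3-methoxybenzyl)-4-oxooxolan-1-ium-2-ide with the (R)-configured 5-(ketal-methyl) substituent | O=C1C[C@H](CC2(c3ccc(OCc4ccccc4)c(OC)c3)OCCO2)[O+](Cc2ccc(OCc3ccccc3)c(OC)c2)[CH-]1 | intermediate (not isolated)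
14 | (2S,5R)-2-(4-benzyloxy-3-methoxybenzyl)-5-{[2-(4-benzyloxy-3-methoxyphenyl)-1,3-dioxolan-2-yl]methyl}oxolan-3-one (trans) | COc1cc(C[C@H]2C(=O)C[C@H](CC3(c4ccc(OCc5ccccc5)c(OC)c4)OCCO3)O2)ccc1OCc1ccccc1 | intermediate (not isolated)
15 | (2R,5R)-2-(4-benzyloxy-3-methoxybenzyl)-5-{[2-(4-benzyloxy-3-methoxyphenyl)-1,3-dioxolan-2-yl]methyl}oxolan-3-one (cis) | COc1cc(C[C@@H]2C(=O)C[C@H](CC3(c4ccc(OCc5ccccc5)c(OC)c4)OCCO3)O2)ccc1OCc1ccccc1 | intermediate
16 | (2R,3R,5R)-2-(4-benzyloxy-3-methoxybenzyl)-5-{[2-(4-benzyloxy-3-methoxyphenyl)-1,3-dioxolan-2-yl]methyl}oxolan-3-ol | COc1cc(C[C@@H]2[C@H](O)C[C@H](CC3(c4ccc(OCc5ccccc5)c(OC)c4)OCCO3)O2)ccc1OCc1ccccc1 | intermediate (not isolated)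
17 | (2R,3R,5R)-2-(4-benzyloxy-3-methoxybenzyl)-5-[2-(4-benzyloxy-3-methoxyphenyl)-2-oxoethyl]oxolan-3-ol | COc1cc(C[C@@H]2[C@H](O)C[C@H](CC(=O)c3ccc(OCc4ccccc4)c(OC)c3)O2)ccc1OCc1ccccc1 | intermediate
18 | renealtin A, (2R,3R,5R)-2-(4-hydroxy-3-methoxybenzyl)-5-[2-(4-hydroxy-3-methoxyphenyl)-2-oxoethyl]oxolan-3-ol | COc1cc(C[C@H]2O[C@@H](CC(=O)c3ccc(O)c(OC)c3)C[C@H]2O)ccc1O | target

## Step count and risks

Total step count: 11. Longest linear sequence: 10 steps (1 → 2 → 3 → 6 → 8 → 9 → 10 → 12 → 15 → 17 → 18; step 3 is the one-step side branch).

**Step 9 (key step).** The likely failure is an unfavourable partition of the ylide and its radical pair: migration of the benzylic group to the enolate oxygen, escape of the radicals from the solvent cage, or carbenoid C–H insertion and dimerisation. Incomplete enrichment of the cis isomer on equilibration is a second concern. The fallback makes the C2–benzylic bond by aldol condensation instead of by the shift. It sets out from 12. Anhydrous acid (CF3CO2H or BF3·OEt2, CH2Cl2, low temperature, 1,3,5-trimethoxybenzene as cation trap) should convert the diazoketone, through attack of the ether oxygen on the diazonium ion and loss of the donor-stabilised benzyl cation, into the C2-unsubstituted (R)-5-{[2-(4-benzyloxy-3-methoxyphenyl)-1,3-dioxolan-2-yl]methyl}oxolan-3-one F1. Amine-catalysed aldol condensation of this ketone with 4-benzyloxy-3-methoxybenzaldehyde at the more acidic C2 position should give the (R,Z)-2-(4-benzyloxy-3-methoxybenzylidene)oxolan-3-one F2. Conjugate reduction with [CuH(PPh3)]6, followed by the DBU equilibration used in step 9, returns to 15.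

**Step 6.** The likely failure is sluggish ketalisation of the donor-deactivated aryl ketone; forcing the temperature would then bring on β-elimination of the benzylic alkoxide or loss of the acid-labile benzylic ether. The fallback changes the order of events so that this ether is introduced only after the ketal. It sets out from 3. Liebeskind–Srogl coupling with 7 should give ethyl (S)-5-(4-benzyloxy-3-methoxyphenyl)-3-hydroxy-5-oxopentanoate F3. The same silyl triflate ketalisation, now with no acid-labile ether present (the hydroxyl is silylated in the flask and released by K2CO3/MeOH on work-up), should give ethyl (S)-4-[2-(4-benzyloxy-3-methoxyphenyl)-1,3-dioxolan-2-yl]-3-hydroxybutanoate F4. Alkylation of its hydroxyl with 5 under PPTS catalysis returns to 9.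

**Step 4.** The likely failure is self-condensation or rearrangement of the very electron-rich imidate outrunning its transfer to the poorly nucleophilic β-hydroxyl, or acid-induced dehydration of the substrate. The fallback replaces cation transfer by reductive etherification. It sets out from 3. TMSCl and imidazole should give ethyl (R)-5-oxo-5-(phenylsulfanyl)-3-(trimethylsilyloxy)pentanoate F5. This silyl ether is condensed with 4-benzyloxy-3-methoxybenzaldehyde and Et3SiH under catalytic TMSOTf at –78 °C, which forms the benzylic ether directly and returns to 6.

**Step 11.** The likely failure is over-reduction of the aryl ketone to the benzylic alcohol, and on to the methylene compound, before both benzyl ethers are cleaved. The fallback moves the hydrogenolysis ahead of the unmasking of the ketone. It sets out from 16, isolated by quenching step 10 with aqueous NH4Cl instead of HCl. H2 and Pd/C in EtOAc with a trace of Et3N should remove both benzyl groups while the carbonyl is still a dioxolane, giving (2R,3R,5R)-2-(4-hydroxy-3-methoxybenzyl)-5-{[2-(4-hydroxy-3-methoxyphenyl)-1,3-dioxolan-2-yl]methyl}oxolan-3-ol F6. Dilute aqueous HCl in THF then liberates the ketone and arrives at 18.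

## Further compounds

F1 | step 9 | (R)-5-{[2-(4-benzyloxy-3-methoxyphenyl)-1,3-dioxolan-2-yl]methyl}oxolan-3-one | O=C1CO[C@@H](CC2(c3ccc(OCc4ccccc4)c(OC)c3)OCCO2)C1
F2 | step 9 | (R,Z)-2-(4-benzyloxy-3-methoxybenzylidene)-5-{[2-(4-benzyloxy-3-methoxyphenyl)-1,3-dioxolan-2-yl]methyl}oxolan-3-one | COc1cc(/C=C2\O[C@@H](CC3(c4ccc(OCc5ccccc5)c(OC)c4)OCCO3)CC2=O)ccc1OCc1ccccc1
F3 | step 6 | ethyl (S)-5-(4-benzyloxy-3-methoxyphenyl)-3-hydroxy-5-oxopentanoate | CCOC(=O)C[C@@H](O)CC(=O)c1ccc(OCc2ccccc2)c(OC)c1
F4 | step 6 | ethyl (S)-4-[2-(4-benzyloxy-3-methoxyphenyl)-1,3-dioxolan-2-yl]-3-hydroxybutanoate | CCOC(=O)C[C@@H](O)CC1(c2ccc(OCc3ccccc3)c(OC)c2)OCCO1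
F5 | step 4 | ethyl (R)-5-oxo-5-(phenylsulfanyl)-3-(trimethylsilyloxy)pentanoate | CCOC(=O)C[C@@H](O[Si](C)(C)C)CC(=O)Sc1ccccc1
F6 | step 11 | (2R,3R,5R)-2-(4-hydroxy-3-methoxybenzyl)-5-{[2-(4-hydroxy-3-methoxyphenyl)-1,3-dioxolan-2-yl]methyl}oxolan-3-ol | COc1cc(C[C@@H]2[C@H](O)C[C@H](CC3(c4ccc(O)c(OC)c4)OCCO3)O2)ccc1O
A1 | alternative 1 | furan | c1ccoc1
A2 | alternative 1 | 1,1,3,3-tetrabromoacetone | O=C(C(Br)Br)C(Br)Br
A3 | alternative 1 | meso-8-oxabicyclo[3.2.1]oct-6-en-3-one | O=C1C[C@H]2C=C[C@@H](C1)O2
A4 | alternative 2 | (R)-3-[4-(tert-butyldimethylsilyloxy)-3-methoxyphenyl]-2-hydroxypropanoic acid | COc1cc(C[C@@H](O)C(=O)O)ccc1O[Si](C)(C)C(C)(C)C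
A5 | alternative 2 | 2-{2-[4-(tert-butyldimethylsilyloxy)-3-methoxyphenyl]-1,3-dithian-2-yl}acetaldehyde | O=CCC1(c2ccc(O[Si](C)(C)C(C)(C)C)c(OC)c2)SCCCS1
A6 | alternative 2 | cis-4-methylene-1,3-dioxolane enol acetal from A4 and A5 | COc1cc(C[C@H]2O[C@@H](CC3(c4ccc(O[Si](C)(C)C(C)(C)C)c(OC)c4)SCCCS3)OC2=C)ccc1O[Si](C)(C)C(C)(C)C
A7 | alternative 2 | all-cis 3-hydroxyoxolane with the ketone as dithiane | COc1cc(C[C@@H]2[C@H](O)C[C@H](CC3(c4ccc(O[Si](C)(C)C(C)(C)C)c(OC)c4)SCCCS3)O2)ccc1O[Si](C)(C)C(C)(C)C
A8 | alternative 3 | (R,Z)-1,7-bis[4-(tert-butyldimethylsilyloxy)-3-methoxyphenyl]-3-hydroxyhept-5-en-1-one | COc1cc(C/C=C\C[C@H](CC(=O)c2ccc(O[Si](C)(C)C(C)(C)C)c(OC)c2)O)ccc1O[Si](C)(C)C(C)(C)C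
A9 | alternative 3 | cis-5,6-epoxide of A8 | COc1cc(C[C@@H]2O[C@@H]2C[C@H](CC(=O)c2ccc(O[Si](C)(C)C(C)(C)C)c(OC)c2)O)ccc1O[Si](C)(C)C(C)(C)C
A10 | alternative 3 | bis(tert-butyldimethylsilyl) ether of renealtin A | COc1cc(C[C@@H]2[C@H](O)C[C@H](CC(=O)c3ccc(O[Si](C)(C)C(C)(C)C)c(OC)c3)O2)ccc1O[Si](C)(C)C(C)(C)C
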